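**Plan**

- Retrosynthetic cuts: the two MOM ethers; then the S–C3 bond of the thiolactone; then the aryl–C(=O)S bond (aryl bromide plus COS); then the epoxide, back to the aryl–C3 bond made from an aryllithium and (S)-2-chloroheptanal; last the aryl–prenyl bond.
- Forward order: the protected hydroquinone is mono-prenylated, the ring position between Br and OMOM is lithiated and joined to the C7 chain, and the chlorohydrin is closed to the trans epoxide. Br/Li exchange and COS capture then let the five-membered sulfur ring, the only ring formed, close before deprotection.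
- Enabling feature: sulfur sits on the benzylic carbon C3 of the 2-benzothiophen-1(3H)-one ring, anti to the hydroxyl on the adjacent chain carbon C1'. This is the pattern left when an ortho C(=O)S group opens a trans aryl epoxide from the back.
- Stereochemistry: C1' comes from enamine-catalysed α-chlorination of heptanal (S) and is inverted to (R) on epoxide closure. The carbinol centre comes from Cornforth-controlled anti addition. C3 (S) arises by SN2 inversion of the (R) benzylic epoxide carbon.

Key step: step 6

Assumption: 2,6-dibromohydroquinone (1) is taken as a catalogue chemical, and the (5S)-imidazolidinone of step 3 is taken to deliver the (S)-chloride; if the sense proved opposite, its enantiomer would be used.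

**Route**

Step 1
Reactants: 1 2,6-dibromohydroquinone
Product: 2 1,3-dibromo-2,5-bis(methoxymethoxy)benzene
Conditions: NaH, MOMCl, DMF, 0 °C → rt
Reagents that add atoms: chloromethyl methyl ether, COCCl
Why: Double Williamson O-alkylation of the bis-phenoxide gives the MOM ethers, which tolerate the organolithium steps, acidify the flanking ring positions for later lithiation and come off under mild acid.

Step 2
Reactants: 2 1,3-dibromo-2,5-bis(methoxymethoxy)benzene; 3 prenyl bromide
Product: 5 1-bromo-2,5-bis(methoxymethoxy)-3-(3-methylbut-2-en-1-yl)benzene, via aryllithium 4 (not isolated)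
Conditions: n-BuLi (1.0 equiv), THF, −78 °C; CuBr·SMe2 (10 mol%), then 3, −78 → 0 °C
Reagents that add atoms: none
Why: The two bromines are equivalent, so one equivalent of n-BuLi gives a single aryllithium by Br/Li exchange, and copper-catalysed allylic substitution at the unhindered CH2 terminus of prenyl bromide (SN2 rather than SN2', which would build a quaternary centre) should give the linear prenyl arene.

Step 3
Reactants: 6 heptanal
Product: 7 (2S)-2-chloroheptanal
Conditions: (5S)-5-benzyl-2,2,3-trimethylimidazolidin-4-one·TFA (5 mol%), 2,3,4,5,6,6-hexachlorocyclohexa-2,4-dien-1-one, acetone, −30 °C; pentane filtration, used at once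
Reagents that add atoms: 2,3,4,5,6,6-hexachlorocyclohexa-2,4-dien-1-one, O=C1C(Cl)=C(Cl)C(Cl)=C(Cl)C1(Cl)Cl
Why: Enamine organocatalysis (asymmetric α-chlorination of aldehydes): the E-enamine of heptanal is chlorinated on the face left open by the benzyl group of the catalyst, which sets the (S) centre at C2.

Step 4
Reactants: 5 1-bromo-2,5-bis(methoxymethoxy)-3-(3-methylbut-2-en-1-yl)benzene; 7 (2S)-2-chloroheptanal
Product: 9 (1R,2S)-1-[2-bromo-3,6-bis(methoxymethoxy)-4-(3-methylbut-2-en-1-yl)phenyl]-2-chloroheptan-1-ol, via aryllithium 8 (not isolated)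
Conditions: LDA (1.05 equiv), THF, −78 °C; then 7, −78 °C; AcOH quench at −78 °C
Reagents that add atoms: none
Why: Directed ortho-lithiation removes the ring proton flanked by Br and OMOM, and 1,2-addition of the aryllithium to the α-chloroaldehyde through the Cornforth (polar Felkin–Anh) arrangement should give the 1,2-anti chlorohydrin, so the (S) C–Cl centre sets the new (R) carbinol centre; at −78 °C loss of LiBr to an aryne and enolisation of the aldehyde should stay slow.

Step 5
Reactants: 9 (1R,2S)-1-[2-bromo-3,6-bis(methoxymethoxy)-4-(3-methylbut-2-en-1-yl)phenyl]-2-chloroheptan-1-ol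
Product: 10 (2R,3R)-2-[2-bromo-3,6-bis(methoxymethoxy)-4-(3-methylbut-2-en-1-yl)phenyl]-3-pentyloxirane
Conditions: KOH, EtOH, 0 °C → rt
Reagents that add atoms: none
Why: Intramolecular Williamson etherification (3-exo-tet): the alkoxide displaces chloride with inversion at C2, turning the anti chlorohydrin into the trans (2R,3R) epoxide without touching the benzylic C–O bond.

Step 6
Reactants: 10 (2R,3R)-2-[2-bromo-3,6-bis(methoxymethoxy)-4-(3-methylbut-2-en-1-yl)phenyl]-3-pentyloxirane
Product: 13 (3S)-3-[(1R)-1-hydroxyhexyl]-4,7-bis(methoxymethoxy)-6-(3-methylbut-2-en-1-yl)-2-benzothiophen-1(3H)-one, via aryllithium 11 (not isolated), via lithium thiocarboxylate 12 (not isolated)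
Conditions: t-BuLi (2 equiv), THF, −78 °C; COS, −78 °C; Ar purge; degassed pH 7 phosphate buffer, −40 °C → rt
Reagents that add atoms: carbonyl sulfide, O=C=S
Why: Br/Li exchange followed by capture of the aryllithium with COS (the sulfur analogue of carboxylation of organolithium and Grignard reagents) gives the aryl thiocarboxylate 12 next to the epoxide. Its sulfur then attacks the benzylic epoxide carbon from the back, forming the S–C3 bond and releasing the C1' oxygen, which the buffer protonates at once. The closest known reaction types are phthalide formation from ortho-carboxy aryl epoxides, phthalan formation when ortho-lithiated aryl oxiranes are trapped with carbonyl electrophiles, and S-alkylation of thiocarboxylates by epoxides. The thiolactone ring (S, C1, C7a, C3a, C3) closes in the 5-exo-tet mode. C3 is set as (S) by SN2 inversion of the (R) benzylic epoxide carbon, while C1' keeps its (R) configuration because its C–O bond is not broken. The step needs S- over O-alkylation (secured by the soft, more nucleophilic sulfur of the thiocarboxylate), attack at the benzylic carbon rather than 6-endo attack at C1' (secured by ring size and benzylic activation), and no acyl shift from S to the C1' oxygen (secured by keeping the medium neutral so that no alkoxide persists).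

Step 7
Reactants: 13 (3S)-3-[(1R)-1-hydroxyhexyl]-4,7-bis(methoxymethoxy)-6-(3-methylbut-2-en-1-yl)-2-benzothiophen-1(3H)-one
Product: 14 asperglaucin A, (3S)-4,7-dihydroxy-3-[(1R)-1-hydroxyhexyl]-6-(3-methylbut-2-en-1-yl)-2-benzothiophen-1(3H)-one
Conditions: HCl (1.25 M in MeOH), THF, 0 °C → rt, Ar
Reagents that add atoms: none
Why: Acid-catalysed acetal exchange with methanol removes both MOM groups; at or below room temperature the thiolactone, the secondary alcohol and the prenyl alkene should survive, and no stereocentre is involved.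

**Compound list**

1 | 2,6-dibromohydroquinone | Oc1cc(Br)c(O)c(Br)c1 | starting material
2 | 1,3-dibromo-2,5-bis(methoxymethoxy)benzene | COCOc1cc(Br)c(OCOC)c(Br)c1 | intermediate
3 | prenyl bromide (1-bromo-3-methylbut-2-ene) | CC(C)=CCBr | starting material
4 | [3-bromo-2,5-bis(methoxymethoxy)phenyl]lithium | [Li]c1cc(OCOC)cc(Br)c1OCOC | intermediate
5 | 1-bromo-2,5-bis(methoxymethoxy)-3-(3-methylbut-2-en-1-yl)benzene | COCOc1cc(Br)c(OCOC)c(CC=C(C)C)c1 | intermediate
6 | heptanal | CCCCCCC=O | starting material
7 | (2S)-2-chloroheptanal | CCCCC[C@H](Cl)C=O | intermediate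
8 | [2-bromo-3,6-bis(methoxymethoxy)-4-(3-methylbut-2-en-1-yl)phenyl]lithium | [Li]c1c(Br)c(OCOC)c(CC=C(C)C)cc1OCOC | intermediate
9 | (1R,2S)-1-[2-bromo-3,6-bis(methoxymethoxy)-4-(3-methylbut-2-en-1-yl)phenyl]-2-chloroheptan-1-ol | CCCCC[C@H](Cl)[C@H](O)c1c(Br)c(OCOC)c(CC=C(C)C)cc1OCOC | intermediate
10 | (2R,3R)-2-[2-bromo-3,6-bis(methoxymethoxy)-4-(3-methylbut-2-en-1-yl)phenyl]-3-pentyloxirane | CCCCC[C@H]1O[C@@H]1c2c(Br)c(OCOC)c(CC=C(C)C)cc2OCOC | intermediate
11 | [2,5-bis(methoxymethoxy)-3-(3-methylbut-2-en-1-yl)-6-[(2R,3R)-3-pentyloxiran-2-yl]phenyl]lithium | CCCCC[C@H]1O[C@@H]1c2c([Li])c(OCOC)c(CC=C(C)C)cc2OCOC | intermediate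
12 | lithium 3,6-bis(methoxymethoxy)-5-(3-methylbut-2-en-1-yl)-2-[(2R,3R)-3-pentyloxiran-2-yl]benzenecarbothioate | CCCCC[C@H]1O[C@@H]1c2c(C(=O)[S-])c(OCOC)c(CC=C(C)C)cc2OCOC.[Li+] | intermediate
13 | (3S)-3-[(1R)-1-hydroxyhexyl]-4,7-bis(methoxymethoxy)-6-(3-methylbut-2-en-1-yl)-2-benzothiophen-1(3H)-one | CCCCC[C@@H](O)[C@H]1SC(=O)c2c(OCOC)c(CC=C(C)C)cc(OCOC)c21 | intermediate
14 | asperglaucin A | CCCCC[C@@H](O)[C@H]1SC(=O)c2c(O)c(CC=C(C)C)cc(O)c21 | target

**Step count**

Total steps: 7. Longest linear sequence: 6 steps (1 → 2 → 5 → 9 → 10 → 13 → 14); step 3 is a one-step branch.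

**Steps most likely to fail**

Step 6. The ortho-lithiated aryl oxirane may decay before COS capture (proton transfer from the oxirane C–H, ring opening). The epoxide may also ionise at the benzylic carbon and lose the C3 configuration, or the acyl group may migrate from sulfur to the C1' oxygen if an alkoxide persists. The fallback sets out from 10 and replaces the anionic thiocarboxylate by a neutral acyl-sulfur nucleophile. The same Br/Li exchange is followed by trapping with dimethylthiocarbamoyl chloride to give the isolable N,N-dimethylthioamide F1. Treating F1 with p-TsOH·H2O in wet MeCN at 0 °C should let the thione sulfur open the epoxide 5-exo with inversion to the cyclic thioimidate iminium tosylate F2. F2 would hydrolyse in the same flask, losing dimethylamine, and the route is rejoined at 13.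

Step 4. The ortho-bromoaryllithium may lose LiBr, the base may erode the configuration of the α-chloroaldehyde, or facial selectivity in the addition may be weak. The fallback sets out from 5 and uses a configurationally robust aldehyde with the leaving group moved to the benzylic carbon. Racemic 1,2-epoxyheptane would be resolved by hydrolytic kinetic resolution with the (salen)Co(III) antipode that hydrolyses the (R)-epoxide (taken to be S,S) to give (2R)-heptane-1,2-diol F3. Silylation with TESCl and imidazole would give the bis(triethylsilyl) ether F4, and Swern oxidation, which cleaves and oxidises only the primary silyl ether, would give (2R)-2-(triethylsilyloxy)heptanal F5. Lithiated 5 (LDA, −78 °C) should add to F5 in the Felkin–Anh sense to give the anti (1S,2R) silyloxy alcohol F6. MsCl and Et3N at −20 °C would give the benzylic mesylate F7, and TBAF would free the C2 alkoxide, which displaces the mesylate with inversion. The route is rejoined at 10, bypassing 7 and 9.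

Step 7. Acid may cyclise the prenyl group onto the neighbouring C7 phenol (chroman formation), methanol may open the thiolactone, or the acyl group may migrate to the C1' oxygen. The fallback sets out from 13 and removes the acetals oxidatively instead of by acid. Ceric ammonium nitrate in MeCN/H2O at 0 °C should convert the bis-MOM hydroquinone into the quinone F8. Brief reduction with aqueous Na2S2O4 in EtOAc would then return the hydroquinone, rejoining the route at 14.

**Further compounds**

F1 | step 6 | 3,6-bis(methoxymethoxy)-N,N-dimethyl-5-(3-methylbut-2-en-1-yl)-2-[(2R,3R)-3-pentyloxiran-2-yl]benzenecarbothioamide | CCCCC[C@H]1O[C@@H]1c2c(C(=S)N(C)C)c(OCOC)c(CC=C(C)C)cc2OCOC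
F2 | step 6 | (3S)-3-[(1R)-1-hydroxyhexyl]-4,7-bis(methoxymethoxy)-N,N-dimethyl-6-(3-methylbut-2-en-1-yl)-3H-2-benzothiophen-1-iminium 4-methylbenzenesulfonate | CCCCC[C@@H](O)[C@H]1SC(=[N+](C)C)c2c(OCOC)c(CC=C(C)C)cc(OCOC)c21.Cc1ccc(cc1)S(=O)(=O)[O-]
F3 | step 4 | (2R)-heptane-1,2-diol | CCCCC[C@@H](O)CO
F4 | step 4 | (2R)-1,2-bis(triethylsilyloxy)heptane | CCCCC[C@@H](O[Si](CC)(CC)CC)CO[Si](CC)(CC)CC
F5 | step 4 | (2R)-2-(triethylsilyloxy)heptanal | CCCCC[C@@H](O[Si](CC)(CC)CC)C=O
F6 | step 4 | (1S,2R)-1-[2-bromo-3,6-bis(methoxymethoxy)-4-(3-methylbut-2-en-1-yl)phenyl]-2-(triethylsilyloxy)heptan-1-ol | CCCCC[C@@H](O[Si](CC)(CC)CC)[C@@H](O)c1c(Br)c(OCOC)c(CC=C(C)C)cc1OCOC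
F7 | step 4 | (1S,2R)-1-[2-bromo-3,6-bis(methoxymethoxy)-4-(3-methylbut-2-en-1-yl)phenyl]-2-(triethylsilyloxy)heptyl methanesulfonate | CCCCC[C@@H](O[Si](CC)(CC)CC)[C@@H](OS(C)(=O)=O)c1c(Br)c(OCOC)c(CC=C(C)C)cc1OCOC
F8 | step 7 | (3S)-3-[(1R)-1-hydroxyhexyl]-6-(3-methylbut-2-en-1-yl)-2-benzothiophene-1,4,7(3H)-trione | CCCCC[C@@H](O)[C@H]1SC(=O)C2=C1C(=O)C=C(CC=C(C)C)C2=O
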